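Remark on numbering: labdane numbering is used for all ring compounds (ring A = C1–C5 and C10; ring B = C5–C10; C18 = 4α-methyl, C19 = 4β axial carbon, C20 on C10, C17 on C8, chain C11–C16 on C9). β is the face of C20, α the face of H-5.

Assumption: the (S)-configured oxazaborolidinium catalyst is taken to leave the Re face of the α-carbon of methacrolein open, as the formyl C–H···O binding model for 2-substituted acroleins predicts; the (R)-catalyst would be used unchanged otherwise if the adduct proved antipodal.

## Analysis of the target

The target is the 15-O-stearoyl ester of (13S)-15-hydroxylabd-8(17)-en-19-oic acid. It is a trans-fused decalin (rings A and B) with an exocyclic methylene at C8, an axial free carboxylic acid (C19) and an equatorial methyl (C18) on C4, the angular methyl C20 on C10, and a C9 chain that branches at C13 and ends in the C15 stearate. There are five stereocenters: C4 (S), C5 (R), C9 (S) and C10 (R) in the bicycle and C13 (S) in the chain. C19, C20 and the C9 chain lie on the β face, H-5 and H-9 on the α face, and C13 is too far from the rings to be controlled by them. The exocyclic alkene rules out hydrogenation and strong acid at the end, and the primary stearate rules out hydrolytic unmasking of the hindered C19 acid. The main difficulty is the pair of quaternary stereocenters C4 and C10, held 1,3-diaxial across ring A, together with C9 next to the quaternary C10. The strategy rests on two features of ring A. C4 carries a methyl and a carbonyl carbon next to the methine C5, which is the pattern methacrolein leaves when ring A is formed by a Diels–Alder reaction onto a ring B diene. C19 is syn-axial to C20, so an oxygen function on C19 can reach the β face of C10 and hand its configuration on to the angular methyl.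

## Retrosynthetic reasoning

The C15–O acyl bond is cut first, giving hydroxy acid 29 and stearoyl chloride 30. Acylation is placed last so that the ester meets no later reagent. The forward step must acylate the unhindered primary alcohol beside the shielded C19 acid, which can at most form a mixed anhydride that aqueous work-up reverses.

29 is traced to 28, in which C15 is a silyl ether and C19 a 2-silylethyl ester, so that one desilylation frees both without hydrolysis. The C8=C17 bond of 28 is then cut by a Wittig transform to the norketone 27. Methylenation is late so that the isomerisable alkene is absent from all earlier steps.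

The C8 carbonyl of 27 is taken back through alcohol 26 to the 8-ene 24, by cutting the C8–O and C9–H bonds (hydroboration–oxidation). This is where C9 is set: addition must come from the α face, opposite the axial C20 on the neighbouring C10.

24 is cut at C9–C11 into enol triflate 17 and iodide 22 (used as its zinc reagent 23). This is the convergent bond. It separates the bicyclic core from C13, which comes from the chiral pool: 22 derives from half-ester 18 through 19, 20 and 21, the acid terminus becoming C15 and the ester terminus C11.

17 comes from ketone 15, which can enolise only toward C8 because C10 is quaternary. 15 is the protected form of keto acid 14, and 14 arises from ketal alcohol 12 by unmasking C9 and oxidising C19. No skeletal bond is cut here.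

The C10–C20 bond is addressed next. 12 is traced to cyclopropane 11 (the C1–C20 bond is re-formed) and 11 to alkene 9 (the methylene is removed from C1 and C10). Direct carbon delivery to C10 would come from the α face, away from the axial C4 substituent; the C19 hydroxyl of 9 can instead deliver the carbon to the β face and so give the trans fusion.

9 is the reduction product of aldehyde 8, and 8 is cut at C4–C5 and C2–C3 into diene 6 and methacrolein 7. This removes ring A and both ring A stereocenters in one operation and leaves two small achiral partners. The forward cycloaddition must be ortho-regioselective, formyl-endo and face-selective under catalyst control.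

Diene 6 is cut at C1–C10 into vinyl bromide 4 and vinylboronate 5 (Suzuki–Miyaura coupling); 4 comes from bromo enone 3 and this from cyclohexenone 1.

## Alternatives that were turned down

Alternative 1: The bicycle is disconnected at C5–C10 and C8–C9, so that both rings unravel into one chain. In the forward direction an E-enal (C9=C10, C20 on C10) would add intramolecularly, on heating or with an aluminium Lewis acid, across an E,E-diene (C5 to C8) through the C1–C4 tether, giving the trans-fused octalin aldehyde A1.
- For: both rings, the angular methyl, the trans fusion and C9 arise in one step, and the C11 formyl group is a handle for the chain. On C20 and C9 this is stronger than the chosen plan, which spends three steps on the C20 relay and four on C9 and C8.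
- Against: the only stereocenter present before cyclisation is the open-chain quaternary C4, which must be made enantiopure without a ring. Its methyl and ester groups differ too little to steer the diene face reliably. The dienophile is β,β-disubstituted, so the quaternary C10 forms slowly. The C8 stereocenter of A1 is later discarded, the 6-ene must be reduced, and the whole chain with C13 is still missing.
- Comparison: the chosen strategy reaches its key step in three steps from achiral materials and lets a catalyst make the one absolute stereochemical decision, whereas here a long linear synthesis precedes the risky step.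

Alternative 2: The C9–C11 bond is disconnected inside a temporary 11-membered lactone that ties C19 to C15. In the forward direction a divalent chromium salt would convert a C17 allylic bromide function into an allylchromium species that adds through C9 to a tethered C11 aldehyde function, giving lactone A2 with the 8(17)-methylene in place.
- For: one step forms C9–C11, sets C9 from the β-face tether and creates the exocyclic alkene without an olefination, and it uses the two oxygen functions of the target as the tether. This is more economical than the coupling, hydroboration, oxidation and methylenation of the chosen route.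
- Against: it is an endgame. It presupposes the complete decalin with C4, C5 and C10 set and a tetrasubstituted 8(9)-alkene, so the main difficulty is untouched. The closure makes a strained medium ring through a bond to a carbon flanked by the quaternary C10. Afterwards the C11 hydroxyl must be removed and the very hindered lactone carbonyl at C19 opened before C15 can be acylated.
- Comparison: the chosen route solves the core first and attaches the chain intermolecularly, at the price of more steps on C8 and C9.

Alternative 3: The C9–C10 bond is disconnected with ring A as an aromatic salicylate. In the forward direction an iridium–phosphoramidite catalyst would ionise an allylic carbonate function and the para carbon of the phenol (C10, bearing the methyl) would attack the allyl terminus C9, closing ring B and giving the cross-conjugated dienone A3.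
- For: the quaternary C10 and C9 are set in one catalytic enantioselective step, the angular methyl is present from the start and needs no relay, and the C9 vinyl group begins the chain. On C10 and C9 this is stronger than the chosen plan.
- Against: A3 is far from the target in oxidation pattern. The C3 ketone must be removed and the 1-ene reduced. C4 is still sp2 and needs C18 with the ester axial, and H-5 must be set trans to C20, so C4 and C5 need separate stereocontrol. A fused rather than spiro dearomatisation through a tether on the ortho carbon, with O- versus C-alkylation and branched versus linear selectivity, is itself uncertain.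
- Comparison: the chosen key step installs C4 and C5 directly in the final substitution pattern of ring A and leaves one relay for C10, whereas this alternative spreads the risk over several late redox and alkylation steps.

Key step: step 4

## Route

Step 1
Reactants: 1 cyclohex-2-en-1-one
Product: 3 2-bromocyclohex-2-en-1-one, via dibromo ketone 2 (not isolated)
Conditions: Br2, CH2Cl2, 0 °C; then Et3N, 0 °C → rt
Reagents that add atoms: bromine, BrBr
Why: Bromine adds across the enone alkene and triethylamine then removes the acidic α-proton with loss of the β-bromide (bromination–dehydrobromination), the standard route to 2-bromo enones; no stereocenter remains.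

Step 2
Reactants: 3 2-bromocyclohex-2-en-1-one
Product: 4 6-bromo-1,4-dioxaspiro[4.5]dec-6-ene
Conditions: HOCH2CH2OH, p-TsOH (cat.), benzene, reflux, Dean–Stark
Reagents that add atoms: ethylene glycol, OCCO
Why: Acid-catalysed ketalisation driven by azeotropic removal of water; with the vinylic bromine the alkene stays at the 6,7-position, and the ketal masks the future C9 carbonyl until step 8.

Step 3
Reactants: 4 6-bromo-1,4-dioxaspiro[4.5]dec-6-ene; 5 vinylboronic acid pinacol ester
Product: 6 6-ethenyl-1,4-dioxaspiro[4.5]dec-6-ene
Conditions: Pd(dppf)Cl2 (3 mol%), K2CO3, dioxane/H2O, 80 °C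
Reagents that add atoms: none
Why: Suzuki–Miyaura coupling of a vinyl bromide with a vinylboronate through zerovalent palladium; the ketal is inert to aqueous carbonate, and the diene is used promptly to avoid dimerisation.

Step 4
Reactants: 6 6-ethenyl-1,4-dioxaspiro[4.5]dec-6-ene; 7 methacrolein
Product: 8 (1S,8aS)-5,5-(ethylenedioxy)-1-methyl-1,2,3,5,6,7,8,8a-octahydronaphthalene-1-carbaldehyde (4β-formyl C19, 4α-methyl C18, H-5 α, 1(10)-ene, C9 ketal)
Conditions: 7 (3 equiv), 20 mol% (S)-3,3-diphenyl-1-(2-methylphenyl)tetrahydro-1H,3H-pyrrolo[1,2-c][1,3,2]oxazaborole + HN(SO2CF3)2 (oxazaborolidinium triflimide), CH2Cl2, −78 → −40 °C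
Reagents that add atoms: none
Why: The protonated oxazaborolidine binds the formyl oxygen of 7, with the formyl C–H held by the ring oxygen, and the activated s-trans enal undergoes a concerted but asynchronous [4+2] addition in which the C2–C3 bond (unsubstituted vinyl terminus to the methylene of 7) runs ahead of the C4–C5 bond. The closest known reaction type is the oxazaborolidinium-catalysed Diels–Alder reaction of 2-substituted acroleins with 1-vinylcycloalkenes and related semicyclic dienes. Ring A is closed as the six-membered cycloadduct ring by suprafacial addition across the s-cis diene of 6, both ring bonds forming in the one pericyclic event. C4 is set by the catalyst, whose aryl group covers the Si face of the α-carbon so that the diene bonds to the Re face; C5 is set relative to C4 by the formyl-endo arrangement, which places C19 cis to C6 and trans to H-5. Ortho regiochemistry is needed and should follow from the larger HOMO coefficient at the unsubstituted terminus C2 and the larger LUMO coefficient at the methylene of 7. Endo orientation of the Lewis-acid-bound formyl group is needed and is favoured because the diene has no bridge to clash with the α-methyl group. Face selection rests on the catalyst alone because 6 is achiral. The ketal carbon next to C10 disfavours the s-trans rotamer of the diene, which helps reactivity, and the low temperature protects the allylic ketal from ionisation.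

Step 5
Reactants: 8 formyl-endo adduct
Product: 9 [(1S,8aS)-5,5-(ethylenedioxy)-1-methyl-1,2,3,5,6,7,8,8a-octahydronaphthalen-1-yl]methanol (4β-hydroxymethyl, 1(10)-ene, C9 ketal)
Conditions: NaBH4, MeOH, 0 °C
Reagents that add atoms: none
Why: Borohydride reduction of the neopentyl aldehyde; C4 is quaternary so nothing can epimerise, and the ketal and alkene are untouched.

Step 6
Reactants: 9 C19 alcohol
Product: 11 cyclopropane alcohol (C20 methylene bridging C1 and C10 on the β face; 4β-hydroxymethyl; 4α-methyl; H-5 α; C9 ketal), via ethylzinc alkoxide 10 (not isolated)
Conditions: Et2Zn (3 equiv), CH2I2 (6 equiv), CH2Cl2, 0 °C → rt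
Reagents that add atoms: diiodomethane, ICI; diethylzinc, CC[Zn]CC (zinc and ethyl appear only in intermediate 10)
Why: Hydroxyl-directed Simmons–Smith cyclopropanation under Furukawa conditions: the zinc alkoxide of the 4β-hydroxymethyl group lies over the β face of the 1(10)-alkene and delivers the methylene there, so C20 is bonded to C10 on the face of C19 and trans to H-5; this fixes C10, while C1 is a transient stereocenter.

Step 7
Reactants: 11 cyclopropane alcohol
Product: 12 4β-(hydroxymethyl)-4α,10β-dimethyl trans-decalin C9 ethylene ketal (H-5 α)
Conditions: H2 (4 atm), PtO2, AcOH, NaOAc, rt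
Reagents that add atoms: none
Why: Catalytic hydrogenolysis of a cyclopropane cleaves the least hindered bond, here C1–C20 between the methine and the methylene, and leaves both bonds to the quaternary C10 intact, so C20 becomes the 10β-methyl with C10 unchanged and the ring fusion trans; the buffered medium is meant to keep the ketal, so that no cyclopropyl ketone can form.

Step 8
Reactants: 12 ketal alcohol
Product: 14 4α,10β-dimethyl-9-oxo trans-decalin-4β-carboxylic acid (H-5 α), via keto alcohol 13 (not isolated)
Conditions: 2 M HCl, acetone, rt; then CrO3, H2SO4, H2O (Jones reagent), 0 °C → rt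
Reagents that add atoms: water, O
Why: Aqueous acid hydrolyses the ketal next to the quaternary C10, and Jones oxidation then takes the primary alcohol through the aldehyde hydrate to the acid; the ketone is inert and no stereocenter is enolisable because C4 and C10 are quaternary.

Step 9
Reactants: 14 keto acid
Product: 15 2-(trimethylsilyl)ethyl ester of 14
Conditions: Me3SiCH2CH2OH, PPh3, DIAD, THF, 0 °C → rt
Reagents that add atoms: 2-(trimethylsilyl)ethanol, C[Si](C)(C)CCO
Why: Mitsunobu esterification in which the hindered carboxylate is the nucleophile and displacement occurs at the unhindered primary carbon of the activated alcohol, so the shielded C19 carbonyl is never attacked; the ester is later cleaved at silicon, again away from that carbonyl.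

Step 10
Reactants: 15 keto ester
Product: 17 8-en-9-yl trifluoromethanesulfonate of 15 (C8=C9 enol triflate), via potassium enolate 16 (not isolated)
Conditions: KN(SiMe3)2, THF, −78 °C; then PhNTf2, −78 → 0 °C
Reagents that add atoms: N-phenylbis(trifluoromethanesulfonimide), O=S(=O)(N(c1ccccc1)S(=O)(=O)C(F)(F)F)C(F)(F)F; potassium hexamethyldisilazide, C[Si](C)(C)[N-][Si](C)(C)C.[K+] (potassium appears only in intermediate 16)
Why: Deprotonation can occur only at C8 because C10 is quaternary and the ester has no α-hydrogen; O-sulfonylation of the enolate by the triflimide gives the vinyl triflate.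

Step 11
Reactants: 18 (R)-methyl hydrogen 3-methylglutarate
Product: 19 methyl (R)-5-hydroxy-3-methylpentanoate
Conditions: BH3·SMe2, THF, 0 °C → rt
Reagents that add atoms: none
Why: Borane reduces the free acid through an acyloxyborane far faster than the methyl ester, so only the acid terminus (future C15) becomes the alcohol; the stereocenter is not involved, and the product is silylated without delay to forestall lactonisation.

Step 12
Reactants: 19 hydroxy ester
Product: 20 methyl (R)-5-[(tert-butyldiphenylsilyl)oxy]-3-methylpentanoate
Conditions: t-BuPh2SiCl, imidazole, DMF, rt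
Reagents that add atoms: tert-butyl(chloro)diphenylsilane, CC(C)(C)[Si](Cl)(c1ccccc1)c1ccccc1
Why: Imidazole-promoted silylation of the primary alcohol; this silyl ether withstands the hydride, zinc, palladium, borane and ylide steps that follow and is removed by fluoride together with the C19 ester.

Step 13
Reactants: 20 silyloxy ester
Product: 21 (S)-5-[(tert-butyldiphenylsilyl)oxy]-3-methylpentan-1-ol
Conditions: i-Bu2AlH (2.2 equiv), CH2Cl2, −78 → 0 °C
Reagents that add atoms: none
Why: Hydride reduction of the ester to the primary alcohol (future C11); the descriptor changes only because the priorities of the two arms change.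

Step 14
Reactants: 21 alcohol
Product: 22 (R)-tert-butyl[(5-iodo-3-methylpentyl)oxy]diphenylsilane
Conditions: I2, PPh3, imidazole, CH2Cl2, 0 °C → rt
Reagents that add atoms: iodine, II
Why: Appel-type iodination of a primary alcohol through the alkoxyphosphonium salt (SN2 at C11); the remote stereocenter is untouched.

Step 15
Reactants: 17 enol triflate; 22 iodide
Product: 24 2-(trimethylsilyl)ethyl (13S)-15-[(tert-butyldiphenylsilyl)oxy]-17-norlabd-8-en-19-oate, via alkylzinc iodide 23 (not isolated)
Conditions: 22, Zn dust, LiCl, THF, 40 °C; then 17, Pd(dppf)Cl2 (5 mol%), THF/NMP, 60 °C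
Reagents that add atoms: zinc, [Zn] (zinc appears only in intermediate 23)
Why: Negishi coupling: zinc inserts into the primary C–I bond, the vinyl triflate adds oxidatively to zerovalent palladium, and transmetalation and reductive elimination form C9–C11; the bidentate ferrocenyl phosphine suppresses β-hydride elimination, and esters and silyl ethers tolerate alkylzinc reagents.

Step 16
Reactants: 24 8-ene
Product: 26 2-(trimethylsilyl)ethyl (13S)-15-[(tert-butyldiphenylsilyl)oxy]-8α-hydroxy-17-norlabdan-19-oate (H-9 α), via alkylborane 25 (not isolated)
Conditions: BH3·SMe2, THF, 0 °C → rt; then NaBO3·4H2O, THF/H2O, rt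
Reagents that add atoms: sodium perborate, [Na+].[Na+].O[B-]1(O)OO[B-](O)(O)OO1; borane–dimethyl sulfide, B.CSC (boron appears only in intermediate 25)
Why: Hydroboration–oxidation of the trisubstituted alkene: boron adds to the less substituted C8 and hydrogen to C9, syn and from the α face, opposite the axial C20 on the neighbouring C10, which sets H-9 α with the chain β and equatorial; oxidation with retention gives the 8α-alcohol, whose configuration is erased in step 17.

Step 17
Reactants: 26 8α-alcohol
Product: 27 2-(trimethylsilyl)ethyl (13S)-15-[(tert-butyldiphenylsilyl)oxy]-8-oxo-17-norlabdan-19-oate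
Conditions: Dess–Martin periodinane, NaHCO3, CH2Cl2, rt
Reagents that add atoms: none
Why: Dess–Martin oxidation of the secondary alcohol under buffered conditions; C9 keeps its equatorial chain, which is also the thermodynamically preferred arrangement.

Step 18
Reactants: 27 8-ketone
Product: 28 2-(trimethylsilyl)ethyl (13S)-15-[(tert-butyldiphenylsilyl)oxy]labd-8(17)-en-19-oate
Conditions: Ph3PCH3Br (slight excess over base), KN(SiMe3)2, THF/toluene, 0 → 70 °C
Reagents that add atoms: methyltriphenylphosphonium bromide, C[P+](c1ccccc1)(c1ccccc1)c1ccccc1.[Br-]
Why: Wittig methylenation of the hindered C8 ketone with the non-stabilised ylide at elevated temperature; should C9 enolise, reprotonation returns the equatorial natural configuration, and no free alkoxide is present to attack the silylethyl ester.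

Step 19
Reactants: 28 doubly protected ester
Product: 29 (13S)-15-hydroxylabd-8(17)-en-19-oic acid, (1S,4aR,5S,8aR)-5-[(3S)-5-hydroxy-3-methylpentyl]-1,4a-dimethyl-6-methylidenedecahydronaphthalene-1-carboxylic acid
Conditions: Bu4NF (5 equiv), THF, 50 °C; cold dilute aq. HCl work-up
Reagents that add atoms: none
Why: Fluoride cleaves the silyl ether at silicon and the 2-(trimethylsilyl)ethyl ester by β-elimination with loss of ethene, both away from the hindered carbonyl, so the hydroxy acid is freed without hydrolysis or hydrogenation.

Step 20
Reactants: 29 hydroxy acid; 30 stearoyl chloride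
Product: 31 (1S,4aR,5S,8aR)-1,4a-dimethyl-6-methylidene-5-[(3S)-3-methyl-5-(octadecanoyloxy)pentyl]decahydronaphthalene-1-carboxylic acid (target)
Conditions: 30 (2.2 equiv), pyridine, DMAP (cat.), CH2Cl2, 0 °C → rt; aq. NaHCO3 work-up, then dilute acid
Reagents that add atoms: none
Why: DMAP-catalysed acylation of the primary alcohol by the acid chloride; the axial neopentyl-type C19 acid can at most form a mixed anhydride, which the bicarbonate work-up hydrolyses at its unhindered stearoyl carbonyl, so the free acid of the target is returned.

## Compound list

1 | cyclohex-2-en-1-one | O=C1C=CCCC1 | starting material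
2 | trans-2,3-dibromocyclohexan-1-one (racemic; configuration inconsequential) | O=C1CCCC(Br)C1Br | intermediate
3 | 2-bromocyclohex-2-en-1-one | O=C1CCCC=C1Br | intermediate
4 | 6-bromo-1,4-dioxaspiro[4.5]dec-6-ene | BrC1=CCCCC12OCCO2 | intermediate
5 | vinylboronic acid pinacol ester | C=CB1OC(C)(C)C(C)(C)O1 | starting material
6 | 6-ethenyl-1,4-dioxaspiro[4.5]dec-6-ene | C=CC1=CCCCC12OCCO2 | intermediate
7 | methacrolein | CC(=C)C=O | starting material
8 | (1S,8aS)-5,5-(ethylenedioxy)-1-methyl-1,2,3,5,6,7,8,8a-octahydronaphthalene-1-carbaldehyde (4β-formyl, 4α-methyl, H-5 α, 1(10)-ene, C9 ketal) | C1CC[C@@H]2C(=CCC[C@]2(C)C=O)C13OCCO3 | intermediate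
9 | [(1S,8aS)-5,5-(ethylenedioxy)-1-methyl-1,2,3,5,6,7,8,8a-octahydronaphthalen-1-yl]methanol | C1CC[C@@H]2C(=CCC[C@]2(C)CO)C13OCCO3 | intermediate
10 | ethylzinc alkoxide of 9 | C1CC[C@@H]2C(=CCC[C@]2(C)CO[Zn]CC)C13OCCO3 | intermediate
11 | cyclopropane alcohol: C20 methylene bridging C1 and C10 on the β face, 4β-hydroxymethyl, 4α-methyl, H-5 α, C9 ethylene ketal | C1CC[C@@H]2[C@@]3(C[C@@H]3CC[C@]2(C)CO)C14OCCO4 | intermediate
12 | 4β-(hydroxymethyl)-4α,10β-dimethyl trans-decalin C9 ethylene ketal (H-5 α) | C1CC[C@@H]2[C@](C)(CCC[C@]2(C)CO)C13OCCO3 | intermediate
13 | 4β-(hydroxymethyl)-4α,10β-dimethyl trans-decalin-9-one (H-5 α) | C1CC[C@@H]2[C@](C)(CCC[C@]2(C)CO)C1=O | intermediate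
14 | 4α,10β-dimethyl-9-oxo trans-decalin-4β-carboxylic acid (H-5 α) | C1CC[C@@H]2[C@](C)(CCC[C@]2(C)C(=O)O)C1=O | intermediate
15 | 2-(trimethylsilyl)ethyl ester of 14 | C1CC[C@@H]2[C@](C)(CCC[C@]2(C)C(=O)OCC[Si](C)(C)C)C1=O | intermediate
16 | potassium 8-en-9-olate of 15 | C=1CC[C@@H]2[C@](C)(CCC[C@]2(C)C(=O)OCC[Si](C)(C)C)C=1[O-].[K+] | intermediate
17 | 8-en-9-yl trifluoromethanesulfonate of 15 | C=1CC[C@@H]2[C@](C)(CCC[C@]2(C)C(=O)OCC[Si](C)(C)C)C=1OS(=O)(=O)C(F)(F)F | intermediate
18 | (R)-methyl hydrogen 3-methylglutarate | COC(=O)C[C@H](C)CC(=O)O | starting material
19 | methyl (R)-5-hydroxy-3-methylpentanoate | COC(=O)C[C@H](C)CCO | intermediate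
20 | methyl (R)-5-[(tert-butyldiphenylsilyl)oxy]-3-methylpentanoate | COC(=O)C[C@H](C)CCO[Si](c1ccccc1)(c1ccccc1)C(C)(C)C | intermediate
21 | (S)-5-[(tert-butyldiphenylsilyl)oxy]-3-methylpentan-1-ol | OCC[C@H](C)CCO[Si](c1ccccc1)(c1ccccc1)C(C)(C)C | intermediate
22 | (R)-tert-butyl[(5-iodo-3-methylpentyl)oxy]diphenylsilane | ICC[C@H](C)CCO[Si](c1ccccc1)(c1ccccc1)C(C)(C)C | intermediate
23 | (R)-{5-[(tert-butyldiphenylsilyl)oxy]-3-methylpentyl}zinc iodide | I[Zn]CC[C@H](C)CCO[Si](c1ccccc1)(c1ccccc1)C(C)(C)C | intermediate
24 | 2-(trimethylsilyl)ethyl (13S)-15-[(tert-butyldiphenylsilyl)oxy]-17-norlabd-8-en-19-oate | C=1CC[C@@H]2[C@](C)(CCC[C@]2(C)C(=O)OCC[Si](C)(C)C)C=1CC[C@H](C)CCO[Si](c1ccccc1)(c1ccccc1)C(C)(C)C | intermediate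
25 | 8α-boryl (BH2) adduct of 24, H-9 α | B[C@@H]1CC[C@@H]2[C@](C)(CCC[C@]2(C)C(=O)OCC[Si](C)(C)C)[C@H]1CC[C@H](C)CCO[Si](c1ccccc1)(c1ccccc1)C(C)(C)C | intermediate
26 | 2-(trimethylsilyl)ethyl (13S)-15-[(tert-butyldiphenylsilyl)oxy]-8α-hydroxy-17-norlabdan-19-oate | O[C@@H]1CC[C@@H]2[C@](C)(CCC[C@]2(C)C(=O)OCC[Si](C)(C)C)[C@H]1CC[C@H](C)CCO[Si](c1ccccc1)(c1ccccc1)C(C)(C)C | intermediate
27 | 2-(trimethylsilyl)ethyl (13S)-15-[(tert-butyldiphenylsilyl)oxy]-8-oxo-17-norlabdan-19-oate | O=C1CC[C@@H]2[C@](C)(CCC[C@]2(C)C(=O)OCC[Si](C)(C)C)[C@H]1CC[C@H](C)CCO[Si](c1ccccc1)(c1ccccc1)C(C)(C)C | intermediate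
28 | 2-(trimethylsilyl)ethyl (13S)-15-[(tert-butyldiphenylsilyl)oxy]labd-8(17)-en-19-oate | C=C1CC[C@@H]2[C@](C)(CCC[C@]2(C)C(=O)OCC[Si](C)(C)C)[C@H]1CC[C@H](C)CCO[Si](c1ccccc1)(c1ccccc1)C(C)(C)C | intermediate
29 | (13S)-15-hydroxylabd-8(17)-en-19-oic acid | C=C1CC[C@@H]2[C@](C)(CCC[C@]2(C)C(=O)O)[C@H]1CC[C@H](C)CCO | intermediate
30 | stearoyl chloride (octadecanoyl chloride) | CCCCCCCCCCCCCCCCCC(=O)Cl | starting material
31 | (1S,4aR,5S,8aR)-1,4a-dimethyl-6-methylidene-5-[(3S)-3-methyl-5-(octadecanoyloxy)pentyl]decahydronaphthalene-1-carboxylic acid | C=C1CC[C@@H]2[C@](C)(CCC[C@]2(C)C(=O)O)[C@H]1CC[C@H](C)CCOC(=O)CCCCCCCCCCCCCCCCC | target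

## Step count and least certain steps

Total step count: 20. Longest linear sequence: 16 steps (steps 1–10 and 15–20); the chain fragment is made in steps 11–14.

**Step 4 (key step).** The strongly acidic boron catalyst may be sequestered by the dioxolane oxygens, or may ionise the allylic ketal. That would lead to loss of the diene or to a poorly organised, less selective background reaction. In addition, the inner substituent at C10 polarises the diene against the ortho sense, and the α-methyl group weakens the endo preference, so erosion of regio-, endo- or face-selectivity is possible. Fallback: setting out from 6 and 7, the cycloaddition would be promoted by the achiral, proton-scavenging Lewis acid Me2AlCl (CH2Cl2, −78 °C) to give the racemic formyl-endo adduct F1, and NaBH4 reduction would give the racemic alcohol F2. Esterification with (S)-naproxen (carbodiimide, DMAP) would give two diastereomers, the (S)-naproxen ester of 9 F3 and the (S)-naproxen ester of the enantiomer of 9 F4, to be separated by chromatography or crystallisation. Reductive cleavage of F3 with LiAlH4 comes back to the route at 9.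

**Step 6.** Delivery from the zinc alkoxide may lose out to undirected attack on the less hindered α face, or to coordination by the ketal oxygens, giving poor facial selectivity. The trisubstituted alkene next to the quaternary ketal carbon may also react slowly, and zinc iodide may open the ketal. Fallback: setting out from 9, the carbon would be delivered through a covalent tether. Acylation with bromoacetyl bromide gives the bromoacetate F5, and N,N'-ditosylhydrazine with DBU converts it into the diazoacetate F6. Rh2(OAc)4-catalysed intramolecular cyclopropanation, which can reach only the β face, gives the cyclopropane-fused seven-membered lactone F7. Saponification (LiOH) gives the hydroxy acid F8, and Barton decarboxylation through the N-acyloxypyridine-2-thione F9 (t-BuSH, visible light) removes the extra carbon and comes back to the route at 11.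

**Step 7.** The ketal may be lost in the acidic medium. The cyclopropyl ketone so exposed would be cleaved at a bond to C10 (methyl on C1 or ring enlargement) or reduced at the carbonyl; incomplete discrimination between the C1–C20 and C10–C20 bonds is a second risk. Fallback: setting out from 11, the ketal would be removed on purpose (dilute HCl, acetone) to give the cyclopropyl ketone F10, which NaBH4 reduces to the cyclopropyl carbinol F11 (C9 configuration inconsequential). With no carbonyl to activate the ring bonds at C10 and no acid-labile group left, hydrogenolysis (H2, PtO2, AcOH) gives the diol F12, and Jones oxidation of both hydroxyls comes back to the route at 14.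

**Step 15.** Transmetalation and reductive elimination at C9, which is flanked by the quaternary C10, may be slow. The alkylpalladium intermediate would then undergo β-hydride elimination, or the triflate would simply be reduced, and the zinc reagent may be protonated before it couples. Fallback: setting out from 22 and 17, the nucleophile would be changed to a four-coordinate boron species that transmetalates through a Pd–O–B bridge. Lithium–iodine exchange (t-BuLi, Et2O, −78 °C) gives the alkyllithium F13, which 9-methoxy-9-borabicyclo[3.3.1]nonane captures as the lithium alkyl(methoxy)borate F14. B-alkyl Suzuki–Miyaura coupling of F14 with 17 (Pd(dppf)Cl2, K3PO4, DMF/H2O) comes back to the route at 24.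

**Step 16.** Hydroboration of the hindered trisubstituted alkene may be sluggish, may show incomplete α-face selectivity, or may be accompanied by slow reduction of the ester by excess borane. Fallback: setting out from 24, epoxidation with mCPBA from the α face gives the 8α,9α-epoxide F15. Meinwald rearrangement (BF3·OEt2, CH2Cl2, −78 °C) shifts hydride from C8 to C9 and gives the 9-epi ketone F16 (H-9 β). Base (DBU, or K2CO3 in MeOH) equilibrates it to the equatorial chain and comes back to the route at 27.

## Further compounds

F1 | step 4 | racemic formyl-endo adduct (both enantiomers of 8) | C1CC[C@@H]2C(=CCC[C@]2(C)C=O)C13OCCO3.C1CC[C@H]2C(=CCC[C@@]2(C)C=O)C13OCCO3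
F2 | step 4 | racemic alcohol (both enantiomers of 9) | C1CC[C@@H]2C(=CCC[C@]2(C)CO)C13OCCO3.C1CC[C@H]2C(=CCC[C@@]2(C)CO)C13OCCO3
F3 | step 4 | (S)-naproxen ester of 9 | C1CC[C@@H]2C(=CCC[C@]2(C)COC(=O)[C@@H](C)c3ccc4cc(OC)ccc4c3)C15OCCO5
F4 | step 4 | (S)-naproxen ester of the enantiomer of 9 | C1CC[C@H]2C(=CCC[C@@]2(C)COC(=O)[C@@H](C)c3ccc4cc(OC)ccc4c3)C15OCCO5
F5 | step 6 | bromoacetate of 9 | C1CC[C@@H]2C(=CCC[C@]2(C)COC(=O)CBr)C13OCCO3
F6 | step 6 | diazoacetate of 9 | C1CC[C@@H]2C(=CCC[C@]2(C)COC(=O)C=[N+]=[N-])C13OCCO3
F7 | step 6 | cyclopropane-fused seven-membered lactone (C20 bonded to the lactone carbonyl, β face) | C1CC[C@@H]2[C@@]3([C@H]4[C@@H]3CC[C@]2(C)COC4=O)C15OCCO5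
F8 | step 6 | hydroxy acid (carboxyl on C20 of the cyclopropane, 4β-hydroxymethyl) | C1CC[C@@H]2[C@@]3([C@H](C(=O)O)[C@@H]3CC[C@]2(C)CO)C14OCCO4
F9 | step 6 | N-acyloxypyridine-2-thione (Barton ester) of F8 | C1CC[C@@H]2[C@@]3([C@H](C(=O)ON4C=CC=CC4=S)[C@@H]3CC[C@]2(C)CO)C15OCCO5
F10 | step 7 | cyclopropyl ketone (C9 ketone, C20 methylene across C1–C10, 4β-hydroxymethyl) | C1CC[C@@H]2[C@@]3(C[C@@H]3CC[C@]2(C)CO)C1=O
F11 | step 7 | cyclopropyl carbinol (C9 hydroxyl, configuration inconsequential) | C1CC[C@@H]2[C@@]3(C[C@@H]3CC[C@]2(C)CO)C1O
F12 | step 7 | 4β-(hydroxymethyl)-4α,10β-dimethyl trans-decalin-9-ol (C9 configuration inconsequential) | C1CC[C@@H]2[C@](C)(CCC[C@]2(C)CO)C1O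
F13 | step 15 | (S)-{5-[(tert-butyldiphenylsilyl)oxy]-3-methylpentyl}lithium | [Li]CC[C@H](C)CCO[Si](c1ccccc1)(c1ccccc1)C(C)(C)C
F14 | step 15 | lithium alkyl(methoxy)borate from F13 and 9-methoxy-9-borabicyclo[3.3.1]nonane | [Li+].CO[B-]1(CC[C@H](C)CCO[Si](c2ccccc2)(c2ccccc2)C(C)(C)C)C2CCCC1CCC2
F15 | step 16 | 8α,9α-epoxide of 24 | O1[C@@H]2CC[C@@H]3[C@](C)(CCC[C@]3(C)C(=O)OCC[Si](C)(C)C)[C@]12CC[C@H](C)CCO[Si](c1ccccc1)(c1ccccc1)C(C)(C)C
F16 | step 16 | 9-epi ketone (H-9 β epimer of 27) | O=C1CC[C@@H]2[C@](C)(CCC[C@]2(C)C(=O)OCC[Si](C)(C)C)[C@@H]1CC[C@H](C)CCO[Si](c1ccccc1)(c1ccccc1)C(C)(C)C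
A1 | alternative 1 | trans-fused octalin aldehyde (C11 formyl on C9, C17 silyloxymethyl on C8, 6-ene, C19 methyl ester) | CC(C)(C)[Si](C)(C)OC[C@H]1C=C[C@@H]2[C@](C)(CCC[C@]2(C)C(=O)OC)[C@H]1C=O
A2 | alternative 2 | 11-membered 19,15-lactone with C11 hydroxyl and 8(17)-methylene (C11 configuration inconsequential) | C=C1CC[C@@H]2[C@](C)(CCC[C@]2(C)C(=O)O3)[C@H]1C(O)C[C@H](C)CC3
A3 | alternative 3 | bicyclic cross-conjugated dienone (C3 ketone, C4 ester, C8 ketal, C9 vinyl, C10 methyl) | O=C1C=C[C@]2(C)[C@@H](C=C)C3(OCCO3)CCC2=C1C(=O)OC
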